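**Remark (assumption):** lignan numbering is used throughout (oxolane O1–C7–C8–C8'–C9'; C9 on C8, C7' on C8'). ArBn stands for 4-(benzyloxy)-3-methoxyphenyl. Compounds 1, 5, 10 and 19 and the reagent tributyl(iodomethyl)stannane are taken as purchasable.

## The problem

Agastinol is a lariciresinol-type lignan: one oxolane ring, O1–C7–C8–C8'–C9', with a guaiacyl group on C7, the acyloxymethyl carbon C9 on C8 and the guaiacylmethyl carbon C7' on C8'. The ring is joined to no other, so the task is three contiguous stereocentres, (7R,8S,8'S), with the C7 aryl trans to the C9 arm and the C9 arm cis to the C7' benzyl group. C7 can be secured first and then steer C8, because a new bond to C8 of a flat five-membered ring forms anti to the neighbouring aryl group. C8 can in turn steer C8', but the 8,8'-cis relation is the crowded one and must be set kinetically, most simply by adding hydrogen to an sp2 C8' from the face away from C9. The sensitive parts are the benzylic ether bond C7–O1 on an electron-rich ring (ionised or epimerised by acid, cleavable by hydrogenolysis), the two free phenols, and the aryl ester on C9, which excludes strong base or hydride late in the route. The ester must go onto C9–OH alone, which is easiest when that is the only free hydroxyl and the phenols are unmasked afterwards. The enabling feature is the sequence C9–C8–C8'–C7': with a C8'=C7' double bond it is a homoallylic alcohol, the product of a [2,3]-Wittig shift of an O–CH2 carbanion on C7' across a C8=C8' double bond of a 2,5-dihydrofuran. The oxygen this requires on C7' is benzylic and so comes from adding an aryl group to an aldehyde.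

## Retrosynthesis

**21 ⇒ 20.** No skeletal bond is cut. C8' is traced back to an sp2 carbon of a C8'=C7' benzylidene, and the three phenols to benzyl ethers, so one hydrogenation both sets C8' and unmasks the phenols. Alkylation or conjugate addition at C8' would have to build the cis relation against the thermodynamic preference, whereas syn addition of H2 anti to the C9 arm gives it directly. The forward step must add hydrogen from the correct face without migrating the double bond and without cleaving C7–O1.

**20 ⇒ 18 + 19.** The ester C–O bond at C9 is cut. The 4-hydroxybenzoyl unit is the only part not derived from a guaiacyl building block, and attaching it late keeps the ester out of all organometallic steps. Alcohol 18 has a single hydroxyl, so nothing more than a standard esterification is asked.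

**18 ⇒ 16 (via 17).** The C8–C9 bond is cut. Cuts at C7–C8 or C8–C8' would have to close the ring and set two centres at once. Removing only C9 leaves a flat 2,5-dihydrofuran whose single ring stereocentre is C7, and lets C9 be delivered intramolecularly from the oxygen on C7'. The C8 stereocentre is exchanged for a carbinol centre at C7' that is easier to make. The forward step must favour the [2,3] over the [1,2] shift and use the face of C8 opposite the C7 aryl group.

**16 ⇒ 15.** The O–CH2Sn bond is cut, a routine etherification of the carbinol.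

**15 ⇒ 9 + 11.** The C7'–aryl bond is cut. The neighbouring option, cutting C7'–H (hydride reduction of the aryl dihydrofuranyl ketone), was set aside for two reasons. The ketone has two sp2 substituents of similar size, which gives an oxazaborolidine little to distinguish. Its preparation by acyl substitution also exposes the acidic C7–H (γ to the carbonyl) to strong bases. Catalytic aryl transfer from zinc to enal 9 forms the bond and the stereocentre together under non-basic conditions. The precursor has one aryl ring and one stereocentre fewer. The catalyst must deliver the aryl group to the Si face regardless of the remote C7 centre.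

**9 ⇒ 8 ⇒ 7.** Only the oxidation level at C7' changes (ester to alcohol to aldehyde). Both steps are neutral or non-basic, which protects C7.

**7 ⇒ 6.** The C8=C8' bond is cut by ring-closing metathesis. Closing the ring by etherification at O1–C7 would need a stereospecific substitution at a benzylic carbon. Metathesis closes it at the one ring bond that bears no stereocentre and places the double bond where the rearrangement needs it. The precursor is an acyclic ether of two simple pieces.

**6 ⇒ 4 + 5.** The O1–C9' bond is cut. This keeps C7 as the carbinol carbon of a resolved alcohol, whose configuration an O-alkylation cannot touch.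

**4 ⇒ 3 ⇒ 2 ⇒ 1.** The C7–C8 bond is cut back to aldehyde 1 and a vinyl nucleophile. The racemic carbinol 2 is resolved by lipase acylation, which gives the (R)-acetate 3; methanolysis releases 4.

**11 ⇒ 10.** The O–benzyl bond is cut, a phenol benzylation.

## Roads not taken

**Alternative 1:** The cut is the C7'–aryl bond. 9-Borabicyclo[3.3.1]nonane adds to the exocyclic methylene of oxolane A1 from the face opposite the C9 arm, and the B-alkyl borane is coupled with aryl bromide 11 under Pd(dppf)Cl2 (divalent palladium precatalyst) and K3PO4 to give A2.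
- Merits: a bulky borane should discriminate the faces of C8' at least as well as hydrogen on a metal surface, no benzylidene needs reducing, and the second aryl group arrives late. On these points the road is as good as or better than the chosen one.
- Weak points: it does not address C8. A1 with its 7,8-trans relation needs a separate solution for the C8–C9 bond, and the silyl group costs a protection and a deprotection before C9 can be acylated.
- Comparison: the chosen plan makes C8, brings in C9 at the right oxidation level and leaves the C7' aryl in place in one operation, so only two steps follow the key step. The price is reliance on hydrogenation for C8'.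

**Alternative 2:** The cuts are O1–C7, C8–C8' and C7'–aryl, all in one step. Propargyl alcohol A3 adds as its alkoxide to arylidene malonate A4, the malonate anion attacks the alkyne bound to the arylpalladium species formed from aryl iodide A5 and Pd2(dba)3 (zerovalent palladium) with a chiral bisphosphine, and reductive elimination gives A6.
- Merits: step economy is clearly better than in the chosen plan, since three bonds and the ring form at once from simple components.
- Weak points: C7 is created in a reversible oxa-Michael addition before palladium is involved, so its configuration would have to come from a dynamic resolution in the cyclisation, which is a demanding and unproven form of control. C8 emerges as a quaternary diester, so a dealkoxycarbonylation, control of the resulting epimerisable C8 next to the benzylidene, and a reduction must follow. The benzylidene geometry places the aryl group away from C8, so the hydrogenation gets less help from allylic strain.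
- Comparison: the chosen plan is longer, but each stereocentre comes from a step whose sense can be predicted: enzyme resolution for C7, catalyst-controlled aryl transfer for C7', suprafacial sigmatropic transfer for C8.

Key step: step 11

## Route

Step 1
Reactants: 1 4-(benzyloxy)-3-methoxybenzaldehyde
Product: 2 rac-1-ArBn-prop-2-en-1-ol
Conditions: CH2=CHMgBr, THF, −78 → 0 °C; aq NH4Cl
Reagents that add atoms: vinylmagnesium bromide, C=C[Mg]Br
Why: Grignard 1,2-addition to an aromatic aldehyde; the new carbinol centre (future C7) is racemic and is resolved in step 2.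

Step 2
Reactants: 2 rac-1-ArBn-prop-2-en-1-ol
Product: 3 (1R)-1-ArBn-prop-2-en-1-yl acetate
Conditions: Novozym 435 (immobilised Candida antarctica lipase B), vinyl acetate, t-BuOMe, 30 °C, stopped near half conversion; chromatography on Et3N-deactivated silica
Reagents that add atoms: vinyl acetate, CC(=O)OC=C
Why: Lipase-catalysed kinetic resolution by irreversible transesterification; by the Kazlauskas rule (aryl large, vinyl medium) the enzyme acylates the (R)-alcohol, so the acetate carries the C7 configuration of the target.

Step 3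
Reactants: 3 (1R)-1-ArBn-prop-2-en-1-yl acetate
Product: 4 (1R)-1-ArBn-prop-2-en-1-ol
Conditions: K2CO3 (cat.), MeOH, 0 °C
Reagents that add atoms: none
Why: Base-catalysed transesterification (Zemplén-type methanolysis) breaks the acyl–oxygen bond only, so C7 keeps its configuration.

Step 4
Reactants: 4 (1R)-1-ArBn-prop-2-en-1-ol; 5 methyl 2-(bromomethyl)prop-2-enoate
Product: 6 methyl 2-({[(1R)-1-ArBn-prop-2-en-1-yl]oxy}methyl)prop-2-enoate
Conditions: NaH, THF, 0 °C; then 5, 0 °C → rt
Reagents that add atoms: none
Why: Williamson etherification of the sodium alkoxide with an allylic bromide (direct and allylic displacement give the same ether); only the O–H bond of 4 reacts, so C7 is untouched.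

Step 5
Reactants: 6 methyl 2-({[(1R)-1-ArBn-prop-2-en-1-yl]oxy}methyl)prop-2-enoate
Product: 7 methyl (5R)-5-ArBn-2,5-dihydrofuran-3-carboxylate
Conditions: second-generation Grubbs catalyst RuCl2(=CHPh)(PCy3)(H2IMes) (5 mol %), CH2Cl2, 40 °C
Reagents that add atoms: none
Why: Ring-closing olefin metathesis to a five-membered ring, driven by loss of ethene; the N-heterocyclic carbene catalyst accepts the 1,1-disubstituted acrylate alkene, and C7 is not involved.

Step 6
Reactants: 7 methyl (5R)-5-ArBn-2,5-dihydrofuran-3-carboxylate
Product: 8 [(5R)-5-ArBn-2,5-dihydrofuran-3-yl]methanol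
Conditions: i-Bu2AlH (2.5 equiv), CH2Cl2, −78 °C; Rochelle salt
Reagents that add atoms: none
Why: 1,2-Reduction of an α,β-unsaturated ester to the allylic alcohol with an aluminium hydride; the reagent is non-basic, so the γ-proton at C7 is not removed.

Step 7
Reactants: 8 [(5R)-5-ArBn-2,5-dihydrofuran-3-yl]methanol
Product: 9 (5R)-5-ArBn-2,5-dihydrofuran-3-carbaldehyde
Conditions: Dess–Martin periodinane, NaHCO3, CH2Cl2, 0 °C → rt
Reagents that add atoms: none
Why: Dess–Martin oxidation of a primary allylic alcohol under buffered conditions, which avoids enolisation towards C7 and dehydrogenation of the dihydrofuran to a furan.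

Step 8
Reactants: 10 4-bromo-2-methoxyphenol
Product: 11 1-(benzyloxy)-4-bromo-2-methoxybenzene
Conditions: BnBr, K2CO3, DMF, rt
Reagents that add atoms: benzyl bromide, BrCc1ccccc1
Why: Williamson benzylation of a phenol.

Step 9
Reactants: 9 (5R)-5-ArBn-2,5-dihydrofuran-3-carbaldehyde; 11 1-(benzyloxy)-4-bromo-2-methoxybenzene
Product: 15 (S)-ArBn[(5R)-5-ArBn-2,5-dihydrofuran-3-yl]methanol, via aryllithium 12 (not isolated), via arylzinc chloride 13 (not isolated), via butyl(aryl)zinc 14 (not isolated)
Conditions: 11 (2 equiv), n-BuLi, t-BuOMe, −78 °C; ZnCl2, 0 °C; n-BuLi; N,N,N',N'-tetraethylethylenediamine; (−)-MIB [(2S)-3-exo-morpholinoisoborneol, 5 mol %], toluene; then 9, 0 °C; aq NH4Cl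
Reagents that add atoms: none
Why: Amino-alcohol-catalysed enantioselective aryl transfer from a mixed alkyl(aryl)zinc to an aldehyde, a reaction type established for α-branched enals; the diamine ties up LiCl and suppresses the uncatalysed addition. The zinc aminoalkoxide of (−)-MIB is expected to deliver the aryl group to the Si face of the formyl group, as in dialkylzinc additions, which gives (S) at C7' under reagent control; the neutral arylzinc leaves the C7 proton alone.

Step 10
Reactants: 15 (S)-ArBn[(5R)-5-ArBn-2,5-dihydrofuran-3-yl]methanol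
Product: 16 tributyl[({(S)-ArBn[(5R)-5-ArBn-2,5-dihydrofuran-3-yl]methyl}oxy)methyl]stannane
Conditions: KH, THF, 0 °C; Bu3SnCH2I, 18-crown-6 (cat.), 0 °C → rt
Reagents that add atoms: tributyl(iodomethyl)stannane, CCCC[Sn](CCCC)(CCCC)CI
Why: Williamson etherification of the potassium alkoxide with an iodomethylstannane, the standard preparation of Wittig–Still substrates; no bond at C7 or C7' is broken.

Step 11
Reactants: 16 tributyl[({(S)-ArBn[(5R)-5-ArBn-2,5-dihydrofuran-3-yl]methyl}oxy)methyl]stannane
Product: 18 [(2R,3S,4E)-2-ArBn-4-(ArBn-methylidene)oxolan-3-yl]methanol, via lithiomethyl ether 17 (not isolated)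
Conditions: n-BuLi (1.2 equiv), THF, −78 °C, then slowly to −60 °C; aq NH4Cl
Reagents that add atoms: none
Why: n-BuLi attacks tin to give a stannate that releases Bu4Sn and the α-alkoxymethyllithium 17, which at −78 °C undergoes a concerted suprafacial [2,3]-sigmatropic shift through a five-membered envelope transition state: C9 bonds to C8, the C7'–O bond breaks on the same face, and the double bond moves to C7'=C8'. The closest known reaction is the Wittig–Still rearrangement of stannylmethyl ethers of secondary allylic alcohols, including 1-cycloalkenyl carbinols, which give 2-alkylidenecycloalkylmethanols. No ring is closed; the oxolane already exists and the five-membered array is only the transition state. The one new stereocentre, C8, is controlled by two elements that agree: the C7 aryl group screens one face of the flat dihydrofuran, and the (S) centre at C7', with its aryl group turned inside and away from C9'H2 as 2-substituted allyl systems prefer, puts the C7'–O bond on the open face. C9 is therefore delivered trans to the C7 aryl (8S), and the C7' aryl ends syn to C8, the E-benzylidene. The step needs the [2,3] shift to win over the [1,2] radical-pair shift, which the benzylic and allylic migrating carbon would otherwise favour; low temperature, fast tin–lithium exchange and only a small excess of n-BuLi (which also avoids deprotonation at C7) are meant to secure this.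

Step 12
Reactants: 18 [(2R,3S,4E)-2-ArBn-4-(ArBn-methylidene)oxolan-3-yl]methanol; 19 4-(benzyloxy)benzoic acid
Product: 20 [(2R,3S,4E)-2-ArBn-4-(ArBn-methylidene)oxolan-3-yl]methyl 4-(benzyloxy)benzoate
Conditions: EDC·HCl, DMAP, CH2Cl2, 0 °C → rt
Reagents that add atoms: none
Why: Steglich-type carbodiimide esterification of the only free hydroxyl, a primary alcohol; no stereocentre is affected.

Step 13
Reactants: 20 [(2R,3S,4E)-2-ArBn-4-(ArBn-methylidene)oxolan-3-yl]methyl 4-(benzyloxy)benzoate
Product: 21 agastinol, [(2R,3S,4S)-4-(4-hydroxy-3-methoxybenzyl)-2-(4-hydroxy-3-methoxyphenyl)oxolan-3-yl]methyl 4-hydroxybenzoate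
Conditions: H2 (1 atm), 10% Pd/C, EtOAc–EtOH, rt; stopped when uptake ceases
Reagents that add atoms: none
Why: Heterogeneous catalytic hydrogenation with hydrogenolysis of the three aryl benzyl ethers. The aryl group of the E-benzylidene lies syn to C8, and allylic 1,3-strain pushes the C9 ester arm pseudoaxial, so hydrogen should add to C8' from the opposite face and give the 8,8'-cis product (8'S). Neutral conditions at 1 atm are chosen to spare the C7–O1 bond.

## Compound list

1 | 4-(benzyloxy)-3-methoxybenzaldehyde | COc1cc(C=O)ccc1OCc1ccccc1 | starting material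
2 | rac-1-[4-(benzyloxy)-3-methoxyphenyl]prop-2-en-1-ol | COc1cc(C(O)C=C)ccc1OCc1ccccc1 | intermediate
3 | (1R)-1-[4-(benzyloxy)-3-methoxyphenyl]prop-2-en-1-yl acetate | C=C[C@@H](OC(C)=O)c1ccc(OCc2ccccc2)c(OC)c1 | intermediate
4 | (1R)-1-[4-(benzyloxy)-3-methoxyphenyl]prop-2-en-1-ol | C=C[C@@H](O)c1ccc(OCc2ccccc2)c(OC)c1 | intermediate
5 | methyl 2-(bromomethyl)prop-2-enoate | C=C(CBr)C(=O)OC | starting material
6 | methyl 2-({[(1R)-1-[4-(benzyloxy)-3-methoxyphenyl]prop-2-en-1-yl]oxy}methyl)prop-2-enoate | C=C[C@@H](OCC(=C)C(=O)OC)c1ccc(OCc2ccccc2)c(OC)c1 | intermediate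
7 | methyl (5R)-5-[4-(benzyloxy)-3-methoxyphenyl]-2,5-dihydrofuran-3-carboxylate | COC(=O)C1=C[C@H](c2ccc(OCc3ccccc3)c(OC)c2)OC1 | intermediate
8 | [(5R)-5-[4-(benzyloxy)-3-methoxyphenyl]-2,5-dihydrofuran-3-yl]methanol | OCC1=C[C@H](c2ccc(OCc3ccccc3)c(OC)c2)OC1 | intermediate
9 | (5R)-5-[4-(benzyloxy)-3-methoxyphenyl]-2,5-dihydrofuran-3-carbaldehyde | O=CC1=C[C@H](c2ccc(OCc3ccccc3)c(OC)c2)OC1 | intermediate
10 | 4-bromo-2-methoxyphenol | COc1cc(Br)ccc1O | starting material
11 | 1-(benzyloxy)-4-bromo-2-methoxybenzene | COc1cc(Br)ccc1OCc1ccccc1 | intermediate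
12 | [4-(benzyloxy)-3-methoxyphenyl]lithium | [Li]c1ccc(OCc2ccccc2)c(OC)c1 | intermediate
13 | [4-(benzyloxy)-3-methoxyphenyl]zinc chloride | Cl[Zn]c1ccc(OCc2ccccc2)c(OC)c1 | intermediate
14 | butyl[4-(benzyloxy)-3-methoxyphenyl]zinc | CCCC[Zn]c1ccc(OCc2ccccc2)c(OC)c1 | intermediate
15 | (S)-[4-(benzyloxy)-3-methoxyphenyl]{(5R)-5-[4-(benzyloxy)-3-methoxyphenyl]-2,5-dihydrofuran-3-yl}methanol | COc1cc([C@H](O)C2=C[C@H](c3ccc(OCc4ccccc4)c(OC)c3)OC2)ccc1OCc1ccccc1 | intermediate
16 | tributyl[({(S)-[4-(benzyloxy)-3-methoxyphenyl][(5R)-5-[4-(benzyloxy)-3-methoxyphenyl]-2,5-dihydrofuran-3-yl]methyl}oxy)methyl]stannane | COc1cc([C@H](OC[Sn](CCCC)(CCCC)CCCC)C2=C[C@H](c3ccc(OCc4ccccc4)c(OC)c3)OC2)ccc1OCc1ccccc1 | intermediate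
17 | [({(S)-[4-(benzyloxy)-3-methoxyphenyl][(5R)-5-[4-(benzyloxy)-3-methoxyphenyl]-2,5-dihydrofuran-3-yl]methyl}oxy)methyl]lithium | COc1cc([C@H](OC[Li])C2=C[C@H](c3ccc(OCc4ccccc4)c(OC)c3)OC2)ccc1OCc1ccccc1 | intermediate
18 | [(2R,3S,4E)-2-[4-(benzyloxy)-3-methoxyphenyl]-4-{[4-(benzyloxy)-3-methoxyphenyl]methylidene}oxolan-3-yl]methanol | COc1cc(/C=C2/CO[C@@H](c3ccc(OCc4ccccc4)c(OC)c3)[C@@H]2CO)ccc1OCc1ccccc1 | intermediate
19 | 4-(benzyloxy)benzoic acid | O=C(O)c1ccc(OCc2ccccc2)cc1 | starting material
20 | [(2R,3S,4E)-2-[4-(benzyloxy)-3-methoxyphenyl]-4-{[4-(benzyloxy)-3-methoxyphenyl]methylidene}oxolan-3-yl]methyl 4-(benzyloxy)benzoate | COc1cc(/C=C2/CO[C@@H](c3ccc(OCc4ccccc4)c(OC)c3)[C@@H]2COC(=O)c2ccc(OCc3ccccc3)cc2)ccc1OCc1ccccc1 | intermediate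
21 | agastinol, [(2R,3S,4S)-4-(4-hydroxy-3-methoxybenzyl)-2-(4-hydroxy-3-methoxyphenyl)oxolan-3-yl]methyl 4-hydroxybenzoate | COc1cc(C[C@@H]2CO[C@@H](c3ccc(O)c(OC)c3)[C@@H]2COC(=O)c2ccc(O)cc2)ccc1O | target

## Step count and risks

Total: 13 steps. Longest linear sequence: 12 steps (steps 1–7 and 9–13, from aldehyde 1); step 8 is a one-step side branch.

**Step 11 (key step).** The [1,2] radical-pair shift may compete, because the migrating carbon is both benzylic and allylic. Proton transfer to the carbanion, or deprotonation at C7 by excess base, would divert material. Facial selectivity at C8 could erode if the inside orientation of the C7' aryl group is less favoured than assumed. Fallback, from carbinol 15 back to alcohol 18: O-alkylation of 15 with tert-butyl bromoacetate (NaH, THF) gives tert-butyl 2-({(S)-ArBn[(5R)-5-ArBn-2,5-dihydrofuran-3-yl]methyl}oxy)acetate F1. Its lithium enolate (LiN(SiMe3)2, THF, −78 → −20 °C) undergoes the ester-enolate [2,3]-Wittig rearrangement across the same allylic system to tert-butyl 2-hydroxy-2-[(2R,3S,4E)-2-ArBn-4-(ArBn-methylidene)oxolan-3-yl]acetate F2, in which C9 arrives with one extra carbon. LiAlH4 gives 1-[(2R,3S,4E)-2-ArBn-4-(ArBn-methylidene)oxolan-3-yl]ethane-1,2-diol F3, NaIO4 cleaves it to (2R,3R,4E)-2-ArBn-4-(ArBn-methylidene)oxolane-3-carbaldehyde F4, and NaBH4 in the same flask reduces this at once to 18. An enolate is less prone to the [1,2] pathway than the unstabilised carbanion.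

**Step 9.** Catalyst control at C7' may be incomplete if the uncatalysed addition is not fully suppressed, or if the bulky α-branched enal binds the zinc catalyst poorly. The facial sense is inferred by analogy with alkyl transfer and would have to be confirmed; the antipodal ligand is available if it is reversed. Fallback, from aldehyde 9 back to 15: aryllithium 12 is added without catalyst (THF, −78 °C) to give 15 together with its epimer (R)-ArBn[(5R)-5-ArBn-2,5-dihydrofuran-3-yl]methanol F5. The mixture is oxidised (Dess–Martin periodinane) to ArBn[(5R)-5-ArBn-2,5-dihydrofuran-3-yl]methanone F6. Corey–Bakshi–Shibata reduction then returns 15, using Me-CBS oxazaborolidine (enantiomer chosen for the S configuration at C7') and BH3·SMe2 on the working model that the α-branched ring alkenyl group is the larger substituent.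

**Step 13.** Hydrogen may be delivered to the wrong face, since the C7 aryl group lies on the face that must be attacked, 1,3 to C8'. The double bond may migrate into the ring on palladium before it is reduced. Once the phenol is free, the benzylic C7–O1 bond may be hydrogenolysed. Fallback, from alcohol 18 to target 21, with the two events separated and a larger group on C9:
- Silylation of 18 (t-BuPh2SiCl, imidazole) gives tert-butyl{[(2R,3S,4E)-2-ArBn-4-(ArBn-methylidene)oxolan-3-yl]methoxy}diphenylsilane F7.
- Alkene-selective hydrogenation (H2, Pd/C poisoned with Ph2S, EtOAc) gives tert-butyl{[(2R,3S,4S)-2-ArBn-4-(ArBn-methyl)oxolan-3-yl]methoxy}diphenylsilane F8, with the benzyl ethers intact, so the outcome at C8' can be checked.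
- Bu4NF gives [(2R,3S,4S)-2-ArBn-4-(ArBn-methyl)oxolan-3-yl]methanol F9.
- Esterification with 19 (EDC·HCl, DMAP) gives [(2R,3S,4S)-2-ArBn-4-(ArBn-methyl)oxolan-3-yl]methyl 4-(benzyloxy)benzoate F10.
- Brief hydrogenolysis (H2, Pd(OH)2/C, EtOAc–EtOH) gives 21.

**Step 2.** Enantiomer discrimination may fall short of what later steps need, and the electron-rich allylic acetate may ionise or undergo allylic transposition during isolation or methanolysis. Fallback, from racemate 2 directly to alcohol 4: Sharpless kinetic resolution (Ti(OiPr)4, D-(−)-diisopropyl tartrate, t-BuOOH, 4 Å molecular sieves, CH2Cl2, −20 °C). With this tartrate the (S)-enantiomer is epoxidised to the erythro epoxy alcohol (R)-ArBn[(2S)-oxiran-2-yl]methanol F11, and (R)-alcohol 4 is recovered without passing through an acetate.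

## Further compounds

F1 | step 11 | tert-butyl 2-({(S)-[4-(benzyloxy)-3-methoxyphenyl][(5R)-5-[4-(benzyloxy)-3-methoxyphenyl]-2,5-dihydrofuran-3-yl]methyl}oxy)acetate | COc1cc([C@H](OCC(=O)OC(C)(C)C)C2=C[C@H](c3ccc(OCc4ccccc4)c(OC)c3)OC2)ccc1OCc1ccccc1
F2 | step 11 | tert-butyl 2-hydroxy-2-[(2R,3S,4E)-2-[4-(benzyloxy)-3-methoxyphenyl]-4-{[4-(benzyloxy)-3-methoxyphenyl]methylidene}oxolan-3-yl]acetate (carbinol carbon unassigned) | COc1cc(/C=C2/CO[C@@H](c3ccc(OCc4ccccc4)c(OC)c3)[C@@H]2C(O)C(=O)OC(C)(C)C)ccc1OCc1ccccc1
F3 | step 11 | 1-[(2R,3S,4E)-2-[4-(benzyloxy)-3-methoxyphenyl]-4-{[4-(benzyloxy)-3-methoxyphenyl]methylidene}oxolan-3-yl]ethane-1,2-diol (carbinol carbon unassigned) | COc1cc(/C=C2/CO[C@@H](c3ccc(OCc4ccccc4)c(OC)c3)[C@@H]2C(O)CO)ccc1OCc1ccccc1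
F4 | step 11 | (2R,3R,4E)-2-[4-(benzyloxy)-3-methoxyphenyl]-4-{[4-(benzyloxy)-3-methoxyphenyl]methylidene}oxolane-3-carbaldehyde | COc1cc(/C=C2/CO[C@@H](c3ccc(OCc4ccccc4)c(OC)c3)[C@@H]2C=O)ccc1OCc1ccccc1
F5 | step 9 | (R)-[4-(benzyloxy)-3-methoxyphenyl]{(5R)-5-[4-(benzyloxy)-3-methoxyphenyl]-2,5-dihydrofuran-3-yl}methanol | COc1cc([C@@H](O)C2=C[C@H](c3ccc(OCc4ccccc4)c(OC)c3)OC2)ccc1OCc1ccccc1
F6 | step 9 | [4-(benzyloxy)-3-methoxyphenyl]{(5R)-5-[4-(benzyloxy)-3-methoxyphenyl]-2,5-dihydrofuran-3-yl}methanone | COc1cc(C(=O)C2=C[C@H](c3ccc(OCc4ccccc4)c(OC)c3)OC2)ccc1OCc1ccccc1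
F7 | step 13 | tert-butyl{[(2R,3S,4E)-2-[4-(benzyloxy)-3-methoxyphenyl]-4-{[4-(benzyloxy)-3-methoxyphenyl]methylidene}oxolan-3-yl]methoxy}diphenylsilane | COc1cc(/C=C2/CO[C@@H](c3ccc(OCc4ccccc4)c(OC)c3)[C@@H]2CO[Si](c2ccccc2)(c2ccccc2)C(C)(C)C)ccc1OCc1ccccc1
F8 | step 13 | tert-butyl{[(2R,3S,4S)-2-[4-(benzyloxy)-3-methoxyphenyl]-4-[4-(benzyloxy)-3-methoxybenzyl]oxolan-3-yl]methoxy}diphenylsilane | COc1cc(C[C@@H]2CO[C@@H](c3ccc(OCc4ccccc4)c(OC)c3)[C@@H]2CO[Si](c2ccccc2)(c2ccccc2)C(C)(C)C)ccc1OCc1ccccc1
F9 | step 13 | [(2R,3S,4S)-2-[4-(benzyloxy)-3-methoxyphenyl]-4-[4-(benzyloxy)-3-methoxybenzyl]oxolan-3-yl]methanol | COc1cc(C[C@@H]2CO[C@@H](c3ccc(OCc4ccccc4)c(OC)c3)[C@@H]2CO)ccc1OCc1ccccc1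
F10 | step 13 | [(2R,3S,4S)-2-[4-(benzyloxy)-3-methoxyphenyl]-4-[4-(benzyloxy)-3-methoxybenzyl]oxolan-3-yl]methyl 4-(benzyloxy)benzoate | COc1cc(C[C@@H]2CO[C@@H](c3ccc(OCc4ccccc4)c(OC)c3)[C@@H]2COC(=O)c2ccc(OCc3ccccc3)cc2)ccc1OCc1ccccc1
F11 | step 2 | (R)-[4-(benzyloxy)-3-methoxyphenyl][(2S)-oxiran-2-yl]methanol | O[C@H](c1ccc(OCc2ccccc2)c(OC)c1)[C@@H]1CO1
A1 | alternative 1 | tert-butyl{[(2R,3S)-2-[4-(benzyloxy)-3-methoxyphenyl]-4-methylideneoxolan-3-yl]methoxy}dimethylsilane | C=C1CO[C@@H](c2ccc(OCc3ccccc3)c(OC)c2)[C@@H]1CO[Si](C)(C)C(C)(C)C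
A2 | alternative 1 | tert-butyl{[(2R,3S,4S)-2-[4-(benzyloxy)-3-methoxyphenyl]-4-[4-(benzyloxy)-3-methoxybenzyl]oxolan-3-yl]methoxy}dimethylsilane | COc1cc(C[C@@H]2CO[C@@H](c3ccc(OCc4ccccc4)c(OC)c3)[C@@H]2CO[Si](C)(C)C(C)(C)C)ccc1OCc1ccccc1
A3 | alternative 2 | prop-2-yn-1-ol | C#CCO
A4 | alternative 2 | dimethyl 2-{[4-(benzyloxy)-3-methoxyphenyl]methylidene}propanedioate | COC(=O)C(=Cc1ccc(OCc2ccccc2)c(OC)c1)C(=O)OC
A5 | alternative 2 | 1-(benzyloxy)-4-iodo-2-methoxybenzene | COc1cc(I)ccc1OCc1ccccc1
A6 | alternative 2 | dimethyl 2-[4-(benzyloxy)-3-methoxyphenyl]-4-{(Z)-[4-(benzyloxy)-3-methoxyphenyl]methylidene}oxolane-3,3-dicarboxylate (C7 as in the target) | COc1cc(/C=C2\CO[C@@H](c3ccc(OCc4ccccc4)c(OC)c3)C2(C(=O)OC)C(=O)OC)ccc1OCc1ccccc1
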